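**Retrosynthetic overview**
1. 21 ⇒ 20: the C7–C8 bond closes the ten-membered ring in a radical step; HAT to an enol angelate gives the C8 α-acyloxy radical, which adds to a butenolide, and loss of sulfinate unveils the exocyclic methylene.
2. 20 ⇒ 7 + 18: C2–C3 by a Felkin–Anh-controlled Mukaiyama aldol addition (sets C3).
3. 7 ⇒ 1 + 2 + 6: enantioselective alkynylation of biacetyl (sets C10), acetylation, ruthenium-catalysed addition of angelic acid to the alkyne.
4. 18 ⇒ 8 + 10 + 15: C4 from the bromo alcohol, C6 by catalytic asymmetric alkylation of crotonaldehyde, butenolide by ring-closing metathesis.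
5. Ring order: butenolide first (step 8), ten-membered carbocycle last (step 11); the only protecting group is one triethylsilyl ether.

Atom labels used below: C1 ketone, C2, C3 (OH), C4 (CH3), C5, C6 (lactone O), C7, C8 (angelate), C9, C10 (CH3, OAc), C11–C13 lactone carbons (C13 = CH2).

Assumption: the sense of induction of the chiral ligand in step 5 is assigned by analogy; if it gives the antipode, its mirror-image ligand is used. In step 1 the ligand enantiomer is chosen to deliver 3.

**Step 1**
Reactants: 1 butane-2,3-dione; 2 ethynyltrimethylsilane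
Product: 3 (3R)-3-hydroxy-3-methyl-5-(trimethylsilyl)pent-4-yn-2-one
Conditions: Zn(OTf)2 (20 mol%), threo-2-(dimethylamino)-1-(4-nitrophenyl)-3-(tert-butyldimethylsilyloxy)propan-1-ol (22 mol%) of the enantiomeric series that gives (R)-3, Et3N (30 mol%), toluene, 50 °C
Reagents that add atoms: none
Why: Catalytic enantioselective alkynylzinc addition to an activated 1,2-dicarbonyl (the protocol known for α-keto esters, applied here by analogy to a 1,2-diketone) stops after one addition because the zinc alkoxide deactivates the second ketone, and the chiral amino alcohol sets the tertiary carbinol C10 (R).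

**Step 2**
Reactants: 3 (3R)-3-hydroxy-3-methyl-5-(trimethylsilyl)pent-4-yn-2-one
Product: 5 (3R)-3-methyl-2-oxopent-4-yn-3-yl acetate, via alkynol 4 (not isolated)
Conditions: K2CO3 (10 mol%), MeOH, 0 °C; cold concentration; then Ac2O, Et3N, DMAP (10 mol%), CH2Cl2, 0 °C to rt
Reagents that add atoms: acetic anhydride, CC(=O)OC(C)=O
Why: Protiodesilylation of the alkynylsilane followed by DMAP-catalysed acetylation of the tertiary α-ketol, telescoped because alkynol 4 is small and volatile; the stereocentre is not touched.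

**Step 3**
Reactants: 5 (3R)-3-methyl-2-oxopent-4-yn-3-yl acetate; 6 angelic acid
Product: 7 (1Z,3R)-3-acetoxy-3-methyl-4-oxopent-1-en-1-yl (2Z)-2-methylbut-2-enoate
Conditions: [RuCl2(p-cymene)]2 (2 mol%), P(4-ClC6H4)3 (6 mol%), DMAP (8 mol%), toluene, 60 °C
Reagents that add atoms: none
Why: Ruthenium-catalysed anti-Markovnikov hydro-oxycarbonylation of a terminal alkyne (via a ruthenium vinylidene) puts the carboxylate on the terminal carbon and gives the Z enol ester, with no new stereocentre and an alkene geometry that does not matter later.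

**Step 4**
Reactants: 8 (2R)-3-bromo-2-methylpropan-1-ol
Product: 9 [(2R)-3-bromo-2-methylpropoxy]triethylsilane
Conditions: Et3SiCl, imidazole, CH2Cl2, 0 °C
Reagents that add atoms: chlorotriethylsilane, CC[Si](Cl)(CC)CC
Why: Standard silylation of a primary alcohol that leaves the methyl-bearing centre (C4) untouched.

**Step 5**
Reactants: 9 [(2R)-3-bromo-2-methylpropoxy]triethylsilane; 10 (2E)-but-2-enal
Product: 13 (2E,4R,6S)-6-methyl-7-[(triethylsilyl)oxy]hept-2-en-4-ol, via Grignard reagent 11 (not isolated), via alkyltitanium triisopropoxide 12 (not isolated)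
Conditions: Mg, THF, 40 °C; Ti(OiPr)4 (3 equiv), −78 °C; then 10, (R)-3-(3,5-diphenylphenyl)-H8-BINOL (3 mol%), Ti(OiPr)4 (1 equiv), CH2Cl2, 0 °C, slow addition
Reagents that add atoms: none
Why: Catalytic asymmetric alkylation of an aldehyde with a Grignard reagent (transmetalation to titanium, then 1,2-addition to the enal under control of the chiral complex formed from Ti(OiPr)4 and the BINOL-type ligand) sets the allylic carbinol C6 (R), while C4 is carried through unchanged (its descriptor changes from R to S only because the substituent priorities change).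

**Step 6**
Reactants: 14 2-(bromomethyl)prop-2-enoic acid
Product: 15 2-[(methylsulfonyl)methyl]prop-2-enoic acid
Conditions: MeSO2Na (1.1 equiv), DMF, rt; aq. HCl
Reagents that add atoms: sodium methanesulfinate, CS(=O)[O-].[Na+]
Why: SN2 displacement of the allylic bromide by sulfinate sulfur installs the allyl sulfone that serves as the radical leaving group in step 11.

**Step 7**
Reactants: 13 (2E,4R,6S)-6-methyl-7-[(triethylsilyl)oxy]hept-2-en-4-ol; 15 2-[(methylsulfonyl)methyl]prop-2-enoic acid
Product: 16 (2E,4R,6S)-6-methyl-7-[(triethylsilyl)oxy]hept-2-en-4-yl 2-[(methylsulfonyl)methyl]prop-2-enoate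
Conditions: DCC, DMAP (5 mol%), CH2Cl2, 0 °C
Reagents that add atoms: none
Why: Steglich esterification of the secondary allylic alcohol with retention at C6.

**Step 8**
Reactants: 16 (2E,4R,6S)-6-methyl-7-[(triethylsilyl)oxy]hept-2-en-4-yl 2-[(methylsulfonyl)methyl]prop-2-enoate
Product: 17 (5R)-5-{(2S)-2-methyl-3-[(triethylsilyl)oxy]propyl}-3-[(methylsulfonyl)methyl]furan-2(5H)-one
Conditions: second-generation Grubbs catalyst (5 mol%), toluene, 80 °C, 0.01 M
Reagents that add atoms: none
Why: Ring-closing metathesis between the acrylate and the propenyl group closes the butenolide with loss of propene and does not touch C6.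

**Step 9**
Reactants: 17 (5R)-5-{(2S)-2-methyl-3-[(triethylsilyl)oxy]propyl}-3-[(methylsulfonyl)methyl]furan-2(5H)-one
Product: 18 (2S)-2-methyl-3-{(2R)-4-[(methylsulfonyl)methyl]-5-oxo-2,5-dihydrofuran-2-yl}propanal
Conditions: (COCl)2, DMSO, CH2Cl2, −78 °C; 17, −78 to −40 °C; iPr2NEt, −78 to 0 °C
Reagents that add atoms: none
Why: Swern oxidation converts a primary triethylsilyl ether directly into the aldehyde (the chlorosulfonium ion cleaves the Si–O bond), and low temperature with a hindered base keeps the α-methyl centre C4 and the butenolide centre C6 intact.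

**Step 10**
Reactants: 7 (1Z,3R)-3-acetoxy-3-methyl-4-oxopent-1-en-1-yl (2Z)-2-methylbut-2-enoate; 18 (2S)-2-methyl-3-{(2R)-4-[(methylsulfonyl)methyl]-5-oxo-2,5-dihydrofuran-2-yl}propanal
Product: 20 (1Z,3R,6S,7S)-3-acetoxy-6-hydroxy-3,7-dimethyl-8-{(2R)-4-[(methylsulfonyl)methyl]-5-oxo-2,5-dihydrofuran-2-yl}-4-oxooct-1-en-1-yl (2Z)-2-methylbut-2-enoate, via silyl enol ether 19 (not isolated)
Conditions: Me3SiCl, LiN(SiMe3)2, THF, −78 °C (internal quench); pentane filtration; then 18, BF3·OEt2, CH2Cl2, −78 °C; aq. NaHCO3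
Reagents that add atoms: none
Why: Mukaiyama aldol addition of the kinetically trapped silyl enol ether of the methyl ketone (internal quench prevents acyl transfer from the α-acetoxy group) to the α-methyl aldehyde through an open transition state follows Felkin–Anh control and gives the 3,4-syn carbinol C3 (S).

**Step 11**
Reactants: 20 (1Z,3R,6S,7S)-3-acetoxy-6-hydroxy-3,7-dimethyl-8-{(2R)-4-[(methylsulfonyl)methyl]-5-oxo-2,5-dihydrofuran-2-yl}-4-oxooct-1-en-1-yl (2Z)-2-methylbut-2-enoate
Product: 21 (3aS,4S,6R,9S,10S,11aR)-6-acetoxy-9-hydroxy-6,10-dimethyl-3-methylidene-2,7-dioxododecahydrocyclodeca[b]furan-4-yl (2Z)-2-methylbut-2-enoate (CNP0141210.5)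
Conditions: Fe(acac)3 (30 mol%), PhSiH3 (3 equiv, syringe pump, 6 h), EtOH/(CH2OH)2 10:1, 1 mM, 60 °C
Reagents that add atoms: none
Why: Proposed new method: hydrogen-atom transfer from the iron hydride formed from Fe(acac)3 and PhSiH3 (trivalent iron) to C9 of the enol ester gives the nucleophilic α-acyloxy radical at C8, which closes the ten-membered ring by Giese-type addition to the electrophilic butenolide carbon C7 anti to the C6 side chain (trans ring fusion, C7 S), with the tether staggered anti to C11 and the angelate in the open sector next to H7 (C8 S), after which the adduct radical expels the methylsulfonyl radical (or, after reduction by divalent iron, the enolate expels methanesulfinate) to give the exocyclic methylene; the closest known reaction types are iron-hydride reductive olefin cross-coupling and radical allylation with allyl sulfones, and slow silane addition at high dilution lets cyclization compete with reduction of the radical.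

**Compound list**
1 | butane-2,3-dione | CC(=O)C(C)=O | starting material
2 | ethynyltrimethylsilane | C#C[Si](C)(C)C | starting material
3 | (3R)-3-hydroxy-3-methyl-5-(trimethylsilyl)pent-4-yn-2-one | CC(=O)[C@](C)(O)C#C[Si](C)(C)C | intermediate
4 | (3R)-3-hydroxy-3-methylpent-4-yn-2-one | CC(=O)[C@](C)(O)C#C | intermediate (not isolated)
5 | (3R)-3-methyl-2-oxopent-4-yn-3-yl acetate | CC(=O)[C@](C)(OC(C)=O)C#C | intermediate
6 | angelic acid, (2Z)-2-methylbut-2-enoic acid | C/C=C(/C)C(=O)O | starting material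
7 | (1Z,3R)-3-acetoxy-3-methyl-4-oxopent-1-en-1-yl (2Z)-2-methylbut-2-enoate | C/C=C(/C)C(=O)O/C=C\[C@@](C)(OC(C)=O)C(C)=O | intermediate
8 | (2R)-3-bromo-2-methylpropan-1-ol | OC[C@@H](C)CBr | starting material
9 | [(2R)-3-bromo-2-methylpropoxy]triethylsilane | CC[Si](CC)(CC)OC[C@@H](C)CBr | intermediate
10 | (2E)-but-2-enal | C/C=C/C=O | starting material
11 | {(2R)-2-methyl-3-[(triethylsilyl)oxy]propyl}magnesium bromide | CC[Si](CC)(CC)OC[C@@H](C)C[Mg]Br | intermediate (not isolated)
12 | triisopropoxy{(2R)-2-methyl-3-[(triethylsilyl)oxy]propyl}titanium | CC[Si](CC)(CC)OC[C@@H](C)C[Ti](OC(C)C)(OC(C)C)OC(C)C | intermediate (not isolated)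
13 | (2E,4R,6S)-6-methyl-7-[(triethylsilyl)oxy]hept-2-en-4-ol | CC[Si](CC)(CC)OC[C@@H](C)C[C@@H](O)/C=C/C | intermediate
14 | 2-(bromomethyl)prop-2-enoic acid | C=C(CBr)C(=O)O | starting material
15 | 2-[(methylsulfonyl)methyl]prop-2-enoic acid | C=C(CS(C)(=O)=O)C(=O)O | intermediate
16 | (2E,4R,6S)-6-methyl-7-[(triethylsilyl)oxy]hept-2-en-4-yl 2-[(methylsulfonyl)methyl]prop-2-enoate | CC[Si](CC)(CC)OC[C@@H](C)C[C@@H](OC(=O)C(=C)CS(C)(=O)=O)/C=C/C | intermediate
17 | (5R)-5-{(2S)-2-methyl-3-[(triethylsilyl)oxy]propyl}-3-[(methylsulfonyl)methyl]furan-2(5H)-one | CC[Si](CC)(CC)OC[C@@H](C)C[C@H]1OC(=O)C(CS(C)(=O)=O)=C1 | intermediate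
18 | (2S)-2-methyl-3-{(2R)-4-[(methylsulfonyl)methyl]-5-oxo-2,5-dihydrofuran-2-yl}propanal | O=C[C@@H](C)C[C@H]1OC(=O)C(CS(C)(=O)=O)=C1 | intermediate
19 | (1Z,3R)-3-acetoxy-3-methyl-4-[(trimethylsilyl)oxy]penta-1,4-dien-1-yl (2Z)-2-methylbut-2-enoate | C/C=C(/C)C(=O)O/C=C\[C@@](C)(OC(C)=O)C(=C)O[Si](C)(C)C | intermediate (not isolated)
20 | (1Z,3R,6S,7S)-3-acetoxy-6-hydroxy-3,7-dimethyl-8-{(2R)-4-[(methylsulfonyl)methyl]-5-oxo-2,5-dihydrofuran-2-yl}-4-oxooct-1-en-1-yl (2Z)-2-methylbut-2-enoate | C/C=C(/C)C(=O)O/C=C\[C@@](C)(OC(C)=O)C(=O)C[C@H](O)[C@@H](C)C[C@H]1OC(=O)C(CS(C)(=O)=O)=C1 | intermediate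
21 | (3aS,4S,6R,9S,10S,11aR)-6-acetoxy-9-hydroxy-6,10-dimethyl-3-methylidene-2,7-dioxododecahydrocyclodeca[b]furan-4-yl (2Z)-2-methylbut-2-enoate | C=C1C(=O)O[C@@H]2C[C@H](C)[C@@H](O)CC(=O)[C@](C)(OC(C)=O)C[C@H](OC(=O)/C(C)=C\C)[C@@H]12 | target

**Totals and risks**
Total step count: 11. Longest linear sequence: 7 steps (8 → 9 → 13 → 16 → 17 → 18 → 20 → 21; steps 4, 5, 7, 8, 9, 10, 11).

The step most likely to fail is step 11. A ten-membered radical ring closure is slow, so the C8 radical may be reduced, may undergo a 1,5-hydrogen shift from C2, or may dimerize, and a wrong C8 epimer cannot be corrected afterwards. The fallback inverts the order of the two unions; it sets out from 7 and 18 and comes back at 21. Intermolecular coupling of 7 with 18 (3 equiv) under the same Fe(acac)3/PhSiH3 conditions at 0.1 M gives the open-chain keto aldehyde (1S,3R)-3-acetoxy-3-methyl-1-{(2R,3S)-2-[(2S)-2-methyl-3-oxopropyl]-4-methylidene-5-oxotetrahydrofuran-3-yl}-4-oxopentyl (2Z)-2-methylbut-2-enoate F1, from which the C8 epimer is separated. The ring is then closed by an intramolecular boron aldol reaction (dicyclohexylboron chloride, Et3N, Et2O, 2 mM, −78 °C) through the dicyclohexylboron enolate F2 to give 21.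

The second risk is step 3. The ruthenium catalyst may add the acid in the Markovnikov sense or trigger migration of the tertiary propargylic acetate. The fallback makes the enol ester by C–O coupling instead; it sets out from 5 and comes back at 7. Rhodium-catalysed trans-hydroboration ([Rh(cod)Cl]2, P(iPr)3, Et3N, pinacolborane, cyclohexane, rt) gives the alkenylboronate (3R,4Z)-3-methyl-2-oxo-5-(4,4,5,5-tetramethyl-1,3,2-dioxaborolan-2-yl)pent-4-en-3-yl acetate F3. Chan–Lam-type coupling of F3 with angelic acid 6 (Cu(OAc)2, Et3N, air, CH2Cl2) gives 7.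

The third risk is step 1. The enantioselectivity of alkynylation on a small, volatile 1,2-diketone is uncertain. The fallback secures C10 by resolution; it sets out from 1 and 2 and comes back at 5. n-BuLi (THF, −78 °C) converts 2 into lithium (trimethylsilyl)acetylide F4, which adds to 1 to give racemic 3-hydroxy-3-methyl-5-(trimethylsilyl)pent-4-yn-2-one F5. The conditions of step 2 give racemic 3-hydroxy-3-methylpent-4-yn-2-one F6 (not isolated) and then racemic 3-methyl-2-oxopent-4-yn-3-yl acetate F7. Preparative chromatography on a chiral stationary phase delivers 5.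

**Further compounds**
F1 | step 11 | (1S,3R)-3-acetoxy-3-methyl-1-{(2R,3S)-2-[(2S)-2-methyl-3-oxopropyl]-4-methylidene-5-oxotetrahydrofuran-3-yl}-4-oxopentyl (2Z)-2-methylbut-2-enoate | C=C1C(=O)O[C@H](C[C@H](C)C=O)[C@H]1[C@@H](OC(=O)/C(C)=C\C)C[C@@](C)(OC(C)=O)C(C)=O
F2 | step 11 | (1S,3R)-3-acetoxy-4-[(dicyclohexylboranyl)oxy]-3-methyl-1-{(2R,3S)-2-[(2S)-2-methyl-3-oxopropyl]-4-methylidene-5-oxotetrahydrofuran-3-yl}pent-4-en-1-yl (2Z)-2-methylbut-2-enoate | C=C1C(=O)O[C@H](C[C@H](C)C=O)[C@H]1[C@@H](OC(=O)/C(C)=C\C)C[C@@](C)(OC(C)=O)C(=C)OB(C2CCCCC2)C2CCCCC2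
F3 | step 3 | (3R,4Z)-3-methyl-2-oxo-5-(4,4,5,5-tetramethyl-1,3,2-dioxaborolan-2-yl)pent-4-en-3-yl acetate | CC(=O)[C@](C)(OC(C)=O)/C=C\B1OC(C)(C)C(C)(C)O1
F4 | step 1 | lithium (trimethylsilyl)acetylide | [Li]C#C[Si](C)(C)C
F5 | step 1 | racemic 3-hydroxy-3-methyl-5-(trimethylsilyl)pent-4-yn-2-one | CC(=O)C(C)(O)C#C[Si](C)(C)C
F6 | step 1 | racemic 3-hydroxy-3-methylpent-4-yn-2-one | CC(=O)C(C)(O)C#C
F7 | step 1 | racemic 3-methyl-2-oxopent-4-yn-3-yl acetate | CC(=O)C(C)(OC(C)=O)C#C
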